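**Target:** (2S)-5,3'-dihydroxy-7,4'-dimethoxy-6-prenyl-2'-[(E)-geranyl]flavanone (17). The SMILES was read as 2S at C2 and E in the geranyl chain.

**Retrosynthetic overview**
1. C2–C1' is cut last: Rh/(S)-bisphosphine 1,4-arylation of chromone 7 with boronic acid 16 dearomatises the γ-pyrone and sets C2 (S), with no protecting groups present.
2. Chromone 7 comes from 6-iodide 5 (Stille prenylation), which comes from 5-hydroxy-7-methoxychromone 4 (iodination ortho to the chelated 5-OH).
3. Chromone 4 comes from the symmetric 2,6-dihydroxy-4-methoxyacetophenone 2 (DMF-DMA annulation; either OH closes to the same ring), made from phloroacetophenone 1.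
4. Boronic acid 16 comes from 5-bromoguaiacol 8: acetal protection, metalation between O and Br with geranylation, then Br→B(OH)2 with loss of the acetal.
5. Ring order: A ring bought (1), pyranone ring C formed in step 2, B ring (from 8) attached in step 8.

**Assumption:** the (S)-biaryl bisphosphine delivers the aryl group to the chromone face that gives 2S (the same sense as (S)-BINAP giving (S)-3-arylcyclohexanones). This is a prediction to confirm by CD on the first run; if the sign is opposite, the (R)-ligand is used and nothing else changes.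

**Route**

Step 1
Reactants: 1 1-(2,4,6-trihydroxyphenyl)ethan-1-one (phloroacetophenone, cheap bulk aromatic)
Product: 2 1-(2,6-dihydroxy-4-methoxyphenyl)ethan-1-one
Conditions: Me2SO4 (1.0 equiv), K2CO3 (1.0 equiv), acetone, reflux
Reagents that add atoms: dimethyl sulfate, COS(=O)(=O)OC
Why: Williamson O-methylation is selective for the para OH, which is the most acidic and the only one not hydrogen-bonded to the ketone.

Step 2
Reactants: 2 1-(2,6-dihydroxy-4-methoxyphenyl)ethan-1-one
Product: 4 5-hydroxy-7-methoxy-4H-chromen-4-one, via enaminone 3 (not isolated)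
Conditions: Me2NCH(OMe)2 (1.5 equiv), toluene, 90 °C; then AcOH, 80 °C
Reagents that add atoms: N,N-dimethylformamide dimethyl acetal, COC(OC)N(C)C
Why: Enaminone formation at the methyl ketone followed by acid-promoted addition–elimination (loss of Me2NH) gives the chromone; the two ortho OH groups are equivalent, so ring closure has no regiochemical issue and the other OH remains as the chelated 5-OH.

Step 3
Reactants: 4 5-hydroxy-7-methoxy-4H-chromen-4-one
Product: 5 5-hydroxy-6-iodo-7-methoxy-4H-chromen-4-one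
Conditions: BnMe3N+ ICl2− (1.05 equiv), CaCO3, CH2Cl2–MeOH (5:2), rt
Reagents that add atoms: benzyltrimethylammonium dichloroiodate, C[N+](C)(C)Cc1ccccc1.Cl[I-]Cl
Why: Electrophilic aromatic iodination of a 5-hydroxy-7-alkoxy benzopyranone with this mild I+ source goes ortho to the free chelated phenol (C6, not C8); the assignment is checked by HMBC from the 5-OH proton.

Step 4
Reactants: 5 5-hydroxy-6-iodo-7-methoxy-4H-chromen-4-one; 6 tributyl(3-methylbut-2-en-1-yl)stannane
Product: 7 5-hydroxy-7-methoxy-6-(3-methylbut-2-en-1-yl)-4H-chromen-4-one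
Conditions: Pd(PPh3)4 (5 mol %), DMF, 90 °C
Reagents that add atoms: none
Why: Stille coupling transfers the allyl group through its unsubstituted CH2 terminus to give the linear prenyl group, and the free chelated phenol is tolerated.

Step 5
Reactants: 8 5-bromo-2-methoxyphenol
Product: 9 4-bromo-2-(1-ethoxyethoxy)-1-methoxybenzene (racemic at the acetal carbon, which is removed in step 7)
Conditions: ethyl vinyl ether (3 equiv), PPTS (5 mol %), CH2Cl2, rt
Reagents that add atoms: ethyl vinyl ether, C=COCC
Why: Acid-catalysed addition of the phenol to the enol ether gives a base-stable 1-ethoxyethyl acetal that directs ortho-metalation and is cleaved later by dilute acid.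

Step 6
Reactants: 9 4-bromo-2-(1-ethoxyethoxy)-1-methoxybenzene; 10 (2E)-1-bromo-3,7-dimethylocta-2,6-diene (geranyl bromide)
Product: 13 1-bromo-2-[(2E)-3,7-dimethylocta-2,6-dien-1-yl]-3-(1-ethoxyethoxy)-4-methoxybenzene, via bromoaryllithium 11 (not isolated), via arylcopper 12 (not isolated)
Conditions: LDA (1.1 equiv), THF, −78 °C, 1 h; CuBr·SMe2 (1.0 equiv), −78 °C; then 10, −78 → −20 °C
Reagents that add atoms: none
Why: Directed ortho-metalation with LDA removes the most acidic proton (between the acetal oxygen and Br) without Br/Li exchange, and the arylcopper formed on transmetalation resists benzyne formation and is allylated at the primary carbon of 10 (SN2) with retention of the E-alkene.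

Step 7
Reactants: 13 1-bromo-2-[(2E)-3,7-dimethylocta-2,6-dien-1-yl]-3-(1-ethoxyethoxy)-4-methoxybenzene
Product: 16 {2-[(2E)-3,7-dimethylocta-2,6-dien-1-yl]-3-hydroxy-4-methoxyphenyl}boronic acid, via aryllithium 14 (not isolated), via lithium borate 15 (not isolated)
Conditions: n-BuLi (1.1 equiv), THF, −78 °C; B(OiPr)3, −78 °C → rt; then 1 M aq. HCl, THF, rt, 1 h
Reagents that add atoms: triisopropyl borate, CC(C)OB(OC(C)C)OC(C)C; water, O
Why: Bromine–lithium exchange and electrophilic borylation give the borate, and the dilute-acid work-up hydrolyses both the B–O-iPr bonds and the very labile ethoxyethyl acetal while leaving the trisubstituted alkenes intact.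

Step 8
Reactants: 7 5-hydroxy-7-methoxy-6-(3-methylbut-2-en-1-yl)-4H-chromen-4-one; 16 {2-[(2E)-3,7-dimethylocta-2,6-dien-1-yl]-3-hydroxy-4-methoxyphenyl}boronic acid (1.8 equiv)
Product: 17 (2S)-2-{2-[(2E)-3,7-dimethylocta-2,6-dien-1-yl]-3-hydroxy-4-methoxyphenyl}-5-hydroxy-7-methoxy-6-(3-methylbut-2-en-1-yl)-2,3-dihydro-4H-chromen-4-one
Conditions: [Rh(OH)((S)-MeO-F12-BIPHEP)]2 (5 mol % Rh), toluene–H2O (10:1), 40 °C, no added base
Reagents that add atoms: none
Why: Rh(I)-catalysed asymmetric 1,4-addition (Hayashi–Miyaura type) inserts the aryl–Rh species across C2=C3 on the face left open by the (S)-bisphosphine and water protonates the Rh enolate, so C2 (S) is set under catalyst control as the γ-pyrone is dearomatised; the base-free medium avoids retro-oxa-Michael opening, which would erode ee and scramble 6- and 8-prenyl isomers.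

**Compound list**
1 | 1-(2,4,6-trihydroxyphenyl)ethan-1-one | CC(=O)c1c(O)cc(O)cc1O | starting material
2 | 1-(2,6-dihydroxy-4-methoxyphenyl)ethan-1-one | CC(=O)c1c(O)cc(OC)cc1O | intermediate
3 | (2E)-1-(2,6-dihydroxy-4-methoxyphenyl)-3-(dimethylamino)prop-2-en-1-one | CN(C)/C=C/C(=O)c1c(O)cc(OC)cc1O | intermediate
4 | 5-hydroxy-7-methoxy-4H-chromen-4-one | COc1cc(O)c2c(c1)OC=CC2=O | intermediate
5 | 5-hydroxy-6-iodo-7-methoxy-4H-chromen-4-one | COc1cc2OC=CC(=O)c2c(O)c1I | intermediate
6 | tributyl(3-methylbut-2-en-1-yl)stannane | CCCC[Sn](CCCC)(CCCC)CC=C(C)C | starting material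
7 | 5-hydroxy-7-methoxy-6-(3-methylbut-2-en-1-yl)-4H-chromen-4-one | COc1cc2OC=CC(=O)c2c(O)c1CC=C(C)C | intermediate
8 | 5-bromo-2-methoxyphenol | COc1ccc(Br)cc1O | starting material
9 | 4-bromo-2-(1-ethoxyethoxy)-1-methoxybenzene (racemic acetal) | CCOC(C)Oc1cc(Br)ccc1OC | intermediate
10 | (2E)-1-bromo-3,7-dimethylocta-2,6-diene | BrC/C=C(\C)CCC=C(C)C | starting material
11 | [6-bromo-2-(1-ethoxyethoxy)-3-methoxyphenyl]lithium | [Li]c1c(Br)ccc(OC)c1OC(C)OCC | intermediate
12 | [6-bromo-2-(1-ethoxyethoxy)-3-methoxyphenyl]copper(I) | [Cu]c1c(Br)ccc(OC)c1OC(C)OCC | intermediate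
13 | 1-bromo-2-[(2E)-3,7-dimethylocta-2,6-dien-1-yl]-3-(1-ethoxyethoxy)-4-methoxybenzene | COc1ccc(Br)c(C/C=C(\C)CCC=C(C)C)c1OC(C)OCC | intermediate
14 | {2-[(2E)-3,7-dimethylocta-2,6-dien-1-yl]-3-(1-ethoxyethoxy)-4-methoxyphenyl}lithium | [Li]c1ccc(OC)c(OC(C)OCC)c1C/C=C(\C)CCC=C(C)C | intermediate
15 | lithium {2-[(2E)-3,7-dimethylocta-2,6-dien-1-yl]-3-(1-ethoxyethoxy)-4-methoxyphenyl}tri(propan-2-yloxy)borate | CC(C)O[B-](OC(C)C)(OC(C)C)c1ccc(OC)c(OC(C)OCC)c1C/C=C(\C)CCC=C(C)C.[Li+] | intermediate
16 | {2-[(2E)-3,7-dimethylocta-2,6-dien-1-yl]-3-hydroxy-4-methoxyphenyl}boronic acid | COc1ccc(B(O)O)c(C/C=C(\C)CCC=C(C)C)c1O | intermediate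
17 | (2S)-2-{2-[(2E)-3,7-dimethylocta-2,6-dien-1-yl]-3-hydroxy-4-methoxyphenyl}-5-hydroxy-7-methoxy-6-(3-methylbut-2-en-1-yl)-2,3-dihydro-4H-chromen-4-one | COc1ccc([C@@H]2CC(=O)c3c(cc(OC)c(CC=C(C)C)c3O)O2)c(C/C=C(\C)CCC=C(C)C)c1O | target

**Totals**
Total steps: 8. Longest linear sequence: 5 (steps 1, 2, 3, 4, 8); the other branch is steps 5, 6, 7, 8.

**Steps most likely to fail, with fallbacks**

Step 8 (key arylation). The boronic acid carries an ortho geranyl group, chromones are sluggish acceptors, and two free phenols are present. The fallback sets out from 7 and 16 and comes back at 17. It gives up catalyst control: the two are coupled with the achiral and much more active [Rh(OH)(cod)]2 (dioxane–H2O, 40 °C) to give the racemic flavanone F1. Preparative chiral SFC then separates 17 from the (2R)-flavanone F2, which is set aside. F2 is not recycled by base, because ring opening would also scramble the prenyl position.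

Step 6 (metalation and geranylation). The risks are benzyne formation from the ortho-bromo aryllithium and SN2' attack on the allylic bromide. The fallback sets out from 8 and comes back at 13. The sodium phenoxide of 8 (NaH, toluene, rt → 60 °C) is C-alkylated by 10 in the non-polar medium at its only free ortho position, giving 3-bromo-2-[(2E)-3,7-dimethylocta-2,6-dien-1-yl]-6-methoxyphenol F3. Ethyl vinyl ether with PPTS then converts F3 into 13.

Step 3 (C6 versus C8 iodination on a 2-unsubstituted chromone). The fallback sets out from 4 and comes back at 7, so it also replaces step 4. The 5-OH of 4 is alkylated with 3-chloro-3-methylbut-1-yne (K2CO3, KI, CuI cat., acetone, reflux) to give 7-methoxy-5-[(2-methylbut-3-yn-2-yl)oxy]-4H-chromen-4-one F4. Lindlar semi-hydrogenation gives 7-methoxy-5-[(2-methylbut-3-en-2-yl)oxy]-4H-chromen-4-one F5. Heating F5 (N,N-diethylaniline, 130 °C) triggers an aromatic Claisen rearrangement that can only deliver the prenyl group to C6 and gives 7.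

**Further compounds**
F1 | step 8 | rac-2-{2-[(2E)-3,7-dimethylocta-2,6-dien-1-yl]-3-hydroxy-4-methoxyphenyl}-5-hydroxy-7-methoxy-6-(3-methylbut-2-en-1-yl)-2,3-dihydro-4H-chromen-4-one | COc1ccc(C2CC(=O)c3c(cc(OC)c(CC=C(C)C)c3O)O2)c(C/C=C(\C)CCC=C(C)C)c1O
F2 | step 8 | (2R)-2-{2-[(2E)-3,7-dimethylocta-2,6-dien-1-yl]-3-hydroxy-4-methoxyphenyl}-5-hydroxy-7-methoxy-6-(3-methylbut-2-en-1-yl)-2,3-dihydro-4H-chromen-4-one | COc1ccc([C@H]2CC(=O)c3c(cc(OC)c(CC=C(C)C)c3O)O2)c(C/C=C(\C)CCC=C(C)C)c1O
F3 | step 6 | 3-bromo-2-[(2E)-3,7-dimethylocta-2,6-dien-1-yl]-6-methoxyphenol | COc1ccc(Br)c(C/C=C(\C)CCC=C(C)C)c1O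
F4 | step 3 | 7-methoxy-5-[(2-methylbut-3-yn-2-yl)oxy]-4H-chromen-4-one | COc1cc(OC(C)(C)C#C)c2c(c1)OC=CC2=O
F5 | step 3 | 7-methoxy-5-[(2-methylbut-3-en-2-yl)oxy]-4H-chromen-4-one | COc1cc(OC(C)(C)C=C)c2c(c1)OC=CC2=O
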